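**Retrosynthetic overview** (halimane numbering: ring A = C1–C5/C10, ring B = C5–C10, side chain C11–C16, methyls C17–C20)
1. Target ⇒ methyl ester 21 + (S)-solketal (ester exchange, ketal removal); 21 ⇒ 1(10),2-diene 20 (diimide).
2. Key disconnection: C5–C10 and C3–C4 of 20 are cut together ⇒ acyclic ene–yne–vinylsilane 18. Both rings form in one gold-catalysed operation: ring B first (C5–C10), ring A immediately after (C3–C4), leaving the C1=C10 alkene in place.
3. 18 ⇒ C5–C6 Negishi coupling, C1–C2 Sonogashira coupling, and alkynol 12 from Eschenmoser–Tanabe opening of epoxy ketone 9.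
4. 9 ⇒ enone 8, whose C8/C9 pair comes from two α'-alkylations of (R)-5-methylcyclohex-2-enone (chain iodide 3 first, then MeI anti to the C8 methyl).
5. 3 ⇒ methyl hydrogen (R)-3-methylglutarate (C13).

Assumption: (R)-5-methylcyclohex-2-en-1-one is bought as a catalogue chiral-pool enone (it is made from (R)-pulegone).

**Route**

Step 1
Reactants: 1 methyl hydrogen (R)-3-methylglutarate [(3R)-5-methoxy-3-methyl-5-oxopentanoic acid]
Product: 2 methyl (3R)-5-hydroxy-3-methylpentanoate
Conditions: BH3·SMe2, THF, 0 °C → rt; MeOH/H2O quench; used crude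
Reagents that add atoms: none
Why: Chemoselective borane reduction of the free carboxylic acid in the presence of the methyl ester; the C13 stereocentre is untouched.

Step 2
Reactants: 2 methyl (3R)-5-hydroxy-3-methylpentanoate
Product: 3 methyl (3S)-5-iodo-3-methylpentanoate
Conditions: PPh3, I2, imidazole, CH2Cl2, 0 °C
Reagents that add atoms: iodine, II
Why: Appel-type iodination of the primary alcohol (SN2 at CH2); the descriptor changes to S only through CIP priorities.

Step 3
Reactants: 4 (5R)-5-methylcyclohex-2-en-1-one; 3 methyl (3S)-5-iodo-3-methylpentanoate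
Product: 6 methyl (3R)-3-methyl-5-[(1S,6R)-6-methyl-2-oxocyclohex-3-en-1-yl]pentanoate, via lithium dienolate 5 (not isolated)
Conditions: LiN(SiMe3)2, THF, −78 °C; then 3, DMPU, −78 → −20 °C
Reagents that add atoms: none
Why: Kinetic α'-deprotonation gives the cross-conjugated dienolate, which is alkylated by the primary iodide (enolate SN2 alkylation); C8 comes from the chiral pool and the new CH centre (mainly trans) is planarised again in step 4.

Step 4
Reactants: 6 methyl (3R)-3-methyl-5-[(1S,6R)-6-methyl-2-oxocyclohex-3-en-1-yl]pentanoate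
Product: 8 methyl (3R)-5-[(1R,6R)-1,6-dimethyl-2-oxocyclohex-3-en-1-yl]-3-methylpentanoate, via lithium dienolate 7 (not isolated)
Conditions: LiN(SiMe3)2, THF, −78 → −30 °C; then MeI, DMPU, −78 → 0 °C
Reagents that add atoms: iodomethane, CI
Why: Second α'-enolate alkylation; the C8 methyl sits pseudo-axial to avoid A1,2 strain with the enolate substituent, so MeI enters anti to it and sets C9 (R) with C20 trans to C17 (expected ≥10:1, as in alkylations of 2,3-dialkylcyclohexanone enolates), while the amide base is too weak to enolise the ester.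

Step 5
Reactants: 8 methyl (3R)-5-[(1R,6R)-1,6-dimethyl-2-oxocyclohex-3-en-1-yl]-3-methylpentanoate
Product: 9 methyl (3R)-5-[(3R,4R)-3,4-dimethyl-2-oxo-7-oxabicyclo[4.1.0]heptan-3-yl]-3-methylpentanoate (epoxide diastereomers)
Conditions: t-BuOOH, DBU, CH2Cl2, rt
Reagents that add atoms: tert-butyl hydroperoxide, CC(C)(C)OO
Why: Nucleophilic (Weitz–Scheffer) epoxidation of the enone under anhydrous conditions that spare the ester; both epoxide diastereomers converge in step 6.

Step 6
Reactants: 9 methyl (3R)-5-[(3R,4R)-3,4-dimethyl-2-oxo-7-oxabicyclo[4.1.0]heptan-3-yl]-3-methylpentanoate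
Product: 12 methyl (3R,6R,7R)-6-ethynyl-9-hydroxy-3,6,7-trimethylnonanoate, via epoxy tosylhydrazone 10 (not isolated), via ynal 11 (not isolated)
Conditions: TsNHNH2, AcOH/CH2Cl2 1:1, −20 °C → rt; concentrate; NaBH4, MeOH, 0 °C
Reagents that add atoms: none
Why: Eschenmoser–Tanabe fragmentation turns the ring ketone into the C10≡C1 alkyne and C6 into an aldehyde, which is reduced in the same flask because β-unsubstituted ynals are labile; C8 and C9 are not involved.

Step 7
Reactants: 12 methyl (3R,6R,7R)-6-ethynyl-9-hydroxy-3,6,7-trimethylnonanoate; 13 (E)-(2-bromoethenyl)trimethylsilane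
Product: 14 methyl (3R,6R,7R)-9-hydroxy-3,6,7-trimethyl-6-[(E)-4-(trimethylsilyl)but-3-en-1-yn-1-yl]nonanoate
Conditions: Pd(PPh3)2Cl2 (3 mol %), CuI (5 mol %), i-Pr2NH, THF, rt
Reagents that add atoms: none
Why: Sonogashira coupling of the terminal alkyne with the vinyl bromide, with retention of the E geometry.

Step 8
Reactants: 14 methyl (3R,6R,7R)-9-hydroxy-3,6,7-trimethyl-6-[(E)-4-(trimethylsilyl)but-3-en-1-yn-1-yl]nonanoate
Product: 15 methyl (3R,6R,7R)-9-iodo-3,6,7-trimethyl-6-[(E)-4-(trimethylsilyl)but-3-en-1-yn-1-yl]nonanoate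
Conditions: PPh3, I2, imidazole (premixed), CH2Cl2, 0 °C
Reagents that add atoms: iodine, II
Why: Appel-type iodination of the primary alcohol; premixing the reagents keeps free iodine away from the vinylsilane.

Step 9
Reactants: 15 methyl (3R,6R,7R)-9-iodo-3,6,7-trimethyl-6-[(E)-4-(trimethylsilyl)but-3-en-1-yn-1-yl]nonanoate; 16 1-bromo-2-methylprop-1-ene
Product: 18 methyl (3R,6R,7R)-3,6,7,11-tetramethyl-6-[(E)-4-(trimethylsilyl)but-3-en-1-yn-1-yl]dodec-10-enoate, via alkylzinc iodide 17 (not isolated)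
Conditions: Zn dust, LiCl, THF, 40 °C; then 16, Pd(dppf)Cl2 (3 mol %), 50 °C
Reagents that add atoms: none
Why: Ester-tolerant zinc insertion into the primary C–I bond followed by Negishi sp3–sp2 coupling installs the trisubstituted C5=C4 alkene without touching any stereocentre.

Step 10
Reactants: 18 methyl (3R,6R,7R)-3,6,7,11-tetramethyl-6-[(E)-4-(trimethylsilyl)but-3-en-1-yn-1-yl]dodec-10-enoate
Product: 20 methyl (3R)-3-methyl-5-[(1R,2R,4aS)-1,2,5,5-tetramethyl-1,2,3,4,4a,5-hexahydronaphthalen-1-yl]pentanoate, via dienylgold complex 19 (not isolated)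
Conditions: [(2-biphenylyl)(t-Bu)2PAu(NCMe)]SbF6 (5 mol %), CH2Cl2/(CF3)2CHOH 10:1, −20 °C → rt; C5 epimer removed on AgNO3–silica
Reagents that add atoms: none
Why: Proposed new method: cationic monovalent gold activates the alkyne, the trisubstituted alkene adds 6-exo-dig through C5 anti to gold (ring B), the C4 tertiary cation (cyclopropyl gold carbene) is captured ipso by the cis-placed vinylsilane (ring A), the β-silyl cation loses Me3Si so the diene is fixed as 1(10),2, and the fluoro alcohol protodeaurates C1; the closest known reaction types are the gold-catalysed formal [4+2] cycloaddition of 1,6-enynes bearing alkenyl or aryl groups on the alkyne and vinylsilane-terminated cation–olefin cyclisation; C5 is set in the first bond formation through a chair with the C8 methyl and the reacting alkene equatorial, the C9 chain axial and the C9 methyl next to the gold-bearing carbon, for which I estimate about 3–4:1 in favour of 5S.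

Step 11
Reactants: 20 methyl (3R)-3-methyl-5-[(1R,2R,4aS)-1,2,5,5-tetramethyl-1,2,3,4,4a,5-hexahydronaphthalen-1-yl]pentanoate
Product: 21 methyl (3R)-3-methyl-5-[(1R,2R,4aS)-1,2,5,5-tetramethyl-1,2,3,4,4a,5,6,7-octahydronaphthalen-1-yl]pentanoate
Conditions: 2-O2NC6H4SO2NHNH2 (5 equiv), Et3N, CH2Cl2, rt
Reagents that add atoms: none
Why: Diimide reduction is selective for the cis-disubstituted C2=C3 bond of the diene over the trisubstituted, neopentyl C1=C10 bond (rate difference of two orders of magnitude); no stereocentre is formed.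

Step 12
Reactants: 21 methyl (3R)-3-methyl-5-[(1R,2R,4aS)-1,2,5,5-tetramethyl-1,2,3,4,4a,5,6,7-octahydronaphthalen-1-yl]pentanoate; 22 (S)-solketal {[(4S)-2,2-dimethyl-1,3-dioxolan-4-yl]methanol}
Product: 23 [(4R)-2,2-dimethyl-1,3-dioxolan-4-yl]methyl (3R)-3-methyl-5-[(1R,2R,4aS)-1,2,5,5-tetramethyl-1,2,3,4,4a,5,6,7-octahydronaphthalen-1-yl]pentanoate
Conditions: 22 (5 equiv), K2CO3 (0.2 equiv), neat, 80 °C, 30 mbar (MeOH removed)
Reagents that add atoms: none
Why: Base-catalysed transesterification driven by removal of methanol; the acyl group has no α-stereocentre and the solketal centre is not involved (its descriptor becomes R only through CIP priorities).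

Step 13
Reactants: 23 [(4R)-2,2-dimethyl-1,3-dioxolan-4-yl]methyl ester of the halimenoic acid
Product: 24 (2R)-2,3-dihydroxypropyl (3R)-3-methyl-5-[(1R,2R,4aS)-1,2,5,5-tetramethyl-1,2,3,4,4a,5,6,7-octahydronaphthalen-1-yl]pentanoate
Conditions: AcOH/H2O 4:1, 40 °C
Reagents that add atoms: none
Why: Mild acid hydrolysis of the isopropylidene ketal, chosen to avoid 1→2 acyl migration and alkene isomerisation; the glycerol centre keeps the configuration delivered by (S)-solketal.

**Compound list**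
1 | methyl hydrogen (R)-3-methylglutarate | C[C@H](CC(=O)O)CC(=O)OC | starting material
2 | methyl (3R)-5-hydroxy-3-methylpentanoate | C[C@H](CCO)CC(=O)OC | intermediate
3 | methyl (3S)-5-iodo-3-methylpentanoate | C[C@H](CCI)CC(=O)OC | intermediate
4 | (5R)-5-methylcyclohex-2-en-1-one | O=C1C=CC[C@@H](C)C1 | starting material
5 | lithium (3R)-3-methylcyclohexa-1,5-dien-1-olate | [Li]OC1=C[C@H](C)CC=C1 | intermediate
6 | methyl (3R)-3-methyl-5-[(1S,6R)-6-methyl-2-oxocyclohex-3-en-1-yl]pentanoate | O=C1C=CC[C@@H](C)[C@@H]1CC[C@@H](C)CC(=O)OC | intermediate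
7 | lithium (3R)-2-[(3R)-5-methoxy-3-methyl-5-oxopentyl]-3-methylcyclohexa-1,5-dien-1-olate | [Li]OC1=C(CC[C@@H](C)CC(=O)OC)[C@H](C)CC=C1 | intermediate
8 | methyl (3R)-5-[(1R,6R)-1,6-dimethyl-2-oxocyclohex-3-en-1-yl]-3-methylpentanoate | O=C1C=CC[C@@H](C)[C@@]1(C)CC[C@@H](C)CC(=O)OC | intermediate
9 | methyl (3R)-5-[(3R,4R)-3,4-dimethyl-2-oxo-7-oxabicyclo[4.1.0]heptan-3-yl]-3-methylpentanoate (epoxide diastereomers) | O=C1C2OC2C[C@@H](C)[C@@]1(C)CC[C@@H](C)CC(=O)OC | intermediate
10 | N'-tosylhydrazone of 9 | Cc1ccc(cc1)S(=O)(=O)NN=C1C2OC2C[C@@H](C)[C@@]1(C)CC[C@@H](C)CC(=O)OC | intermediate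
11 | methyl (3R,6R,7R)-6-ethynyl-3,6,7-trimethyl-9-oxononanoate | O=CC[C@@H](C)[C@@](C#C)(C)CC[C@@H](C)CC(=O)OC | intermediate
12 | methyl (3R,6R,7R)-6-ethynyl-9-hydroxy-3,6,7-trimethylnonanoate | OCC[C@@H](C)[C@@](C#C)(C)CC[C@@H](C)CC(=O)OC | intermediate
13 | (E)-(2-bromoethenyl)trimethylsilane | C[Si](C)(C)/C=C/Br | starting material
14 | methyl (3R,6R,7R)-9-hydroxy-3,6,7-trimethyl-6-[(E)-4-(trimethylsilyl)but-3-en-1-yn-1-yl]nonanoate | OCC[C@@H](C)[C@@](C#C/C=C/[Si](C)(C)C)(C)CC[C@@H](C)CC(=O)OC | intermediate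
15 | methyl (3R,6R,7R)-9-iodo-3,6,7-trimethyl-6-[(E)-4-(trimethylsilyl)but-3-en-1-yn-1-yl]nonanoate | ICC[C@@H](C)[C@@](C#C/C=C/[Si](C)(C)C)(C)CC[C@@H](C)CC(=O)OC | intermediate
16 | 1-bromo-2-methylprop-1-ene | CC(C)=CBr | starting material
17 | alkylzinc iodide derived from 15 (C–ZnI in place of C–I) | I[Zn]CC[C@@H](C)[C@@](C#C/C=C/[Si](C)(C)C)(C)CC[C@@H](C)CC(=O)OC | intermediate
18 | methyl (3R,6R,7R)-3,6,7,11-tetramethyl-6-[(E)-4-(trimethylsilyl)but-3-en-1-yn-1-yl]dodec-10-enoate | CC(C)=CCC[C@@H](C)[C@@](C#C/C=C/[Si](C)(C)C)(C)CC[C@@H](C)CC(=O)OC | intermediate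
19 | σ-dienylgold complex of 20 (gold with its (2-biphenylyl)di-tert-butylphosphine ligand on C1) | C[C@H](CC[C@@]1(C)C2=C([Au-][P+](C(C)(C)C)(C(C)(C)C)c3ccccc3-c3ccccc3)C=CC(C)(C)[C@@H]2CC[C@H]1C)CC(=O)OC | intermediate
20 | methyl (3R)-3-methyl-5-[(1R,2R,4aS)-1,2,5,5-tetramethyl-1,2,3,4,4a,5-hexahydronaphthalen-1-yl]pentanoate | C[C@H](CC[C@@]1(C)C2=CC=CC(C)(C)[C@@H]2CC[C@H]1C)CC(=O)OC | intermediate
21 | methyl (3R)-3-methyl-5-[(1R,2R,4aS)-1,2,5,5-tetramethyl-1,2,3,4,4a,5,6,7-octahydronaphthalen-1-yl]pentanoate | C[C@H](CC[C@@]1(C)C2=CCCC(C)(C)[C@@H]2CC[C@H]1C)CC(=O)OC | intermediate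
22 | (S)-solketal, [(4S)-2,2-dimethyl-1,3-dioxolan-4-yl]methanol | CC1(C)OC[C@H](CO)O1 | starting material
23 | [(4R)-2,2-dimethyl-1,3-dioxolan-4-yl]methyl (3R)-3-methyl-5-[(1R,2R,4aS)-1,2,5,5-tetramethyl-1,2,3,4,4a,5,6,7-octahydronaphthalen-1-yl]pentanoate | C[C@H](CC[C@@]1(C)C2=CCCC(C)(C)[C@@H]2CC[C@H]1C)CC(=O)OC[C@H]1COC(C)(C)O1 | intermediate
24 | (2R)-2,3-dihydroxypropyl (3R)-3-methyl-5-[(1R,2R,4aS)-1,2,5,5-tetramethyl-1,2,3,4,4a,5,6,7-octahydronaphthalen-1-yl]pentanoate | C[C@H](CC[C@@]1(C)C2=CCCC(C)(C)[C@@H]2CC[C@H]1C)CC(=O)OC[C@H](O)CO | target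

**Step count**
Total: 13 steps. Longest linear sequence: 13 steps (1 → 24); 11 steps from enone 4.

**Steps most likely to fail, with fallbacks**

Step 10 (gold bicyclisation). It is unprecedented for a 1,7-enyne with a vinylsilane terminator. It may stop after ring B, rearrange, or give a poor C5 ratio. Fallback, from 18 back to 20: separate the two ring closures. Cyclise 18 with the same gold catalyst in MeOH/CH2Cl2, so that methanol takes the C4 cation (alkoxycyclisation), giving the monocyclic tertiary methyl ether F1. Then ionise F1 with catalytic Me3SiOTf in CH2Cl2 at −78 °C. Ring A closes by a vinylsilane-terminated cation–olefin cyclisation and the route is rejoined at 20. The C5 epimers can be separated at the F1 stage.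

Step 6 (Eschenmoser–Tanabe fragmentation). The ketone is flanked by a quaternary carbon and the product is an aldehyde that can react with the hydrazide. Fallback, from 8 back to 12: cut the enone double bond of 8 by ozonolysis with NaBH4 work-up to the triol F2. Cleave its terminal 1,2-diol with NaIO4 to the δ-lactol F3 (C1 is lost and put back in the next operation). Ohira–Bestmann homologation of F3 (dimethyl (1-diazo-2-oxopropyl)phosphonate, K2CO3, MeOH) then gives alkynol 12.

Step 3 (α'-alkylation with an unactivated iodide). Slow alkylation can lead to proton exchange and double alkylation. Fallback, from 4 (with 3) back to 6: convert 4 with Me2NNH2 into the N,N-dimethylhydrazone F4. Alkylate its aza-enolate (LDA, THF, −78 °C) with 3 to give the alkylated hydrazone F5. Cleave the hydrazone with aqueous CuCl2 to return to 6.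

**Further compounds**
F1 | step 10 | methyl (3R)-5-[(1R,2E,3R,6R)-3-(2-methoxypropan-2-yl)-1,6-dimethyl-2-[(2E)-3-(trimethylsilyl)prop-2-en-1-ylidene]cyclohexyl]-3-methylpentanoate | C[C@H](CC[C@@]1(C)/C(=C/C=C/[Si](C)(C)C)[C@H](C(C)(C)OC)CC[C@H]1C)CC(=O)OC
F2 | step 6 | methyl (3R,6R,7R)-6-(1,2-dihydroxyethyl)-9-hydroxy-3,6,7-trimethylnonanoate (carbinol epimers) | OCC[C@@H](C)[C@@](C(O)CO)(C)CC[C@@H](C)CC(=O)OC
F3 | step 6 | methyl (3R)-5-[(3R,4R)-2-hydroxy-3,4-dimethyloxan-3-yl]-3-methylpentanoate (anomers) | OC1OCC[C@@H](C)[C@@]1(C)CC[C@@H](C)CC(=O)OC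
F4 | step 3 | 1,1-dimethyl-2-[(5R)-5-methylcyclohex-2-en-1-ylidene]hydrazine | CN(C)N=C1C=CC[C@@H](C)C1
F5 | step 3 | methyl (3R)-5-[(1S,6R)-2-(2,2-dimethylhydrazinylidene)-6-methylcyclohex-3-en-1-yl]-3-methylpentanoate | CN(C)N=C1C=CC[C@@H](C)[C@@H]1CC[C@@H](C)CC(=O)OC
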